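Assumptions on the chemistry: (a) the sense of induction of the dirhodium prolinate catalyst is taken from the accepted facial model (the S catalyst gives (1R,2S)-cyclopropanes from styrene and donor/acceptor aryldiazoacetates), which calls for Rh2(S-DOSP)4 to reach (5R,6R)-14; the mirror-image catalyst is equally available should the sense prove opposite; (b) desacylcynaropicrin 27 is taken as a purchasable chiral-pool guaianolide.

## The problem

Target 33 is a heptacyclic dimer of two guaianolides. A cyclohexene (ring D: C2, C1, C10, C14, C15', C4') joins an enone half (unit A: cyclopentenone ring A, seven-membered ring B, lactone ring C) to a cyclopentanone half (unit B: rings E and F, lactone ring G) through the spiro carbon C4'. Guaiane numbering is used, unprimed for unit A and primed for unit B; α and β refer to the usual drawing with the lactone oxygen on C6 α. Ten stereocentres must be set. Unit A has H-5 and H-6 cis and a trans-fused lactone (5β-H, 6β-H, 7α-H, 10α-H), a C5 configuration that the common natural guaianolides do not offer, so this half must be built. Unit B has the common 1α,5α,6β,7α core but an 8β-hydroxyl. The C6 oxygen can direct hydrogen to C7. C5 decides which face of a C2=C1–C10=C14 diene is open. The α-face of unit B decides C4'. C10 can only be fixed last, because its hydrogen is γ to the ring A ketone. Two α-methylene lactones, the 4-methylene-cyclopentenone and the exocyclic C10'=C14' alkene rule out nucleophiles, hydride, hydrogenation and strong base at the end; C5–H and C10–H are both vinylogously acidic. Ring B (C1, C5–C10) carries oxygen at C6, the C14 branch at C10 and is fused to ring A at C1–C5. This is the pattern formed when a C5=C1–C10 vinylcarbenoid adds across a C6–C9 1-oxygenated diene, so an enantioselective cyclopropanation/Cope sequence is the direct way to create the unusual C5/C6 pair.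

## Retrosynthesis

**Ring D and C10.** Target 33 is traced to the β,γ-unsaturated ketone 32 by returning the C10 hydrogen to C2. Adduct 32 is then cut at C2–C4' and C14–C15' into trienone 31 and exocyclic enone 30. A stepwise ionic or radical union across the same two bonds would have to join C2 and C4', both α to a carbonyl, which is polarity-mismatched. The cycloaddition pairs exactly these carbons ("ortho" orientation) and is the known mode of assembly of spiro-linked guaianolide dimers. The precursors are two C15 monomers and no C–C bond is made after the union. The forward reaction must attack 30 on its α-face, attack 31 anti to C6 with the ketone endo, and then move H-2 to C10 on the same face.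

**The diene.** Trienone 31 is too reactive to store, so it is released from mesylate 26 by elimination across C10–C14. Mesylate 26 comes from alcohol 25 and silyl ether 24. The C10 centre in 24–26 is irrelevant because it is erased. Keeping C14 as an oxygenated carbon retains the carbon delivered by the carbenoid ester.

**The two methylenes.** Silyl ether 24 is cut at C4–C15 and C11–C13 back to keto-lactone 21 (double Mannich methylenation). This cannot be done after the union, where unit B's ketone would compete. It cannot be done before the enone exists, because only the C1=C2 enone makes C4 the sole kinetic enolisation site of the ketone.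

**Ring C and the enone.** Enone 21 comes from ketal 19 by hydrolysis and migration of C1=C10 into conjugation. Lactone 19 is cut at the C12–O bond to hydroxy ester 18. A tert-butyl ester is chosen so that lactonisation cannot precede the setting of C7.

**C7 and C14.** Hydroxy ester 18 is traced to allylic alcohol 17; the C6 hydroxyl must deliver hydrogen to its own face of C7=C8 to give the trans lactone. Alcohol 17 comes from diol 16, silyl ether 15 and the diester 14. The C14 ester must be reduced before any lactone exists, and C14–O is capped so that it cannot direct hydrogenation of C1=C10.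

**Ring B (key cut).** Diester 14 is cut at C9–C10 and C5–C6 into vinyldiazoacetate 5 and siloxydiene 12. Cuts elsewhere in ring B (for example C1–C10 or C7–C8) would leave the C5/C6 pair to be made separately. This cut creates both centres in one stereospecific event from two achiral, six-step fragments. The forward step needs a chiral dirhodium tetraprolinate for absolute control, reaction at C8=C9 only, and an (E)-enol ether.

**The fragments.** Diazo ester 5 comes from ester 4 by diazo transfer. Ester 4 is cut at C1–C10 into enol triflate 2 and zinc reagent 3, and 2 comes from ketal ketone 1. Diene 12 comes from enal 11, which is cut at C7–C11 into imine 7 and bromide 8; 7 comes from aldehyde 6.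

**Unit B.** Enone 30 is traced through formate 29 (inversion at C8') and enone 28 (oxidation at C3') to diol 27. This pool material already holds C1', C5', C6' and C7' and all three exocyclic methylenes. Only C8' has to be corrected, at the cost of one substitution on a sensitive substrate.

## Roads not taken

**Alternative 1:** Rings A and D would be closed together. A cyclic 1,3-diketone condenses with an aldehyde at C2 of a ring B/C precursor, and the resulting C2=C4' alkylidene dione adds intramolecularly across a C1=C10–C14=C15' diene. This forms C1–C2 and C4'–C15' and gives the spiro-dione pentacycle A1.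
- Merits: a cascade that makes two rings, two C–C bonds and the quaternary spiro carbon without an intermolecular union, without an excess partner and without a free trienone.
- Weak points: the dione ring of A1 is prochiral, so C4' only becomes a stereocentre once the two carbonyls are told apart. Rings F and G with five stereocentres must then be built on a crowded spiro core. The alkene ends at C10=C14 and must be walked to C1=C2 with the same C10 problem as here. The 5,6-cis ring B/C precursor still has to be made.
- Comparison: this road is better at closing ring D. The chosen plan sets against it that unit B arrives complete, that C4' follows from a known face preference, and that nothing remains to be built after the union.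

**Alternative 2:** Unit B would be made de novo by cutting C6'–C7' and the lactone C–O bond. Divalent chromium turns a 2-(bromomethyl)acrylate into an allylchromium that attacks the C6' aldehyde through C7', and the alkoxide lactonises, closing rings F and G to the silyl ether A2.
- Merits: the α-methylene lactone and the C6'/C7' relationship arise in one step, and C8' is built with the right configuration rather than inverted.
- Weak points: a seven-membered ring is closed by an intramolecular carbonyl addition (dilution, large excess of chromium). The open-chain precursor with C1', C5' and C8' in place is long to make. A2 still lacks the C3' ketone. Unit A and the union remain unsolved.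
- Comparison: this road is better in that no inversion is carried out on a multiply unsaturated natural product and no pool supply is needed. The chosen plan sets against it three steps to 30 instead of a long linear sequence, and spends its effort on unit A, which no natural source provides.

**Alternative 3:** Ring F would be closed at C8'–C9' by a carbonyl-ene reaction. An alkylaluminium chloride activates a C8' aldehyde, C9' of an isopropenyl group attacks it, and a C14' hydrogen moves to oxygen, giving the 13-nor lactone A3 with the C8' carbinol and the C10'=C14' methylene.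
- Merits: atom-economical; the hydroxyl and the exocyclic alkene arise together; the lactone is already present.
- Weak points: the C8' configuration rests on the transition-state conformation of a medium-ring ene closure and may be mixed or wrong. A3 lacks C13' and the C3' ketone, which must be added later next to a free hydroxyl. Unit A is again untouched.
- Comparison: this road is better in making the C8' carbinol and the C10' methylene in one event, while the chosen plan's inversion at C8' is its weakest single operation. Against this the chosen plan sets a well-understood SN2 inversion with a fallback, and a unit B whose other four centres are secure.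

Key step: step 7

## Route

Step 1
Reactants: 1 1,4-dioxaspiro[4.4]nonan-7-one
Product: 2 1,4-dioxaspiro[4.4]non-7-en-7-yl trifluoromethanesulfonate
Conditions: LiN(SiMe3)2, THF, −78 °C; PhNTf2, −78 → 0 °C
Reagents that add atoms: N-phenylbis(trifluoromethanesulfonimide), O=S(=O)(N(c1ccccc1)S(=O)(=O)C(F)(F)F)C(F)(F)F
Why: Kinetic enolisation toward C5 (the α-carbon remote from the ketal, less hindered and not prone to β-alkoxide loss) and O-triflation of the lithium enolate (enol triflate formation) fix the future C1=C5 double bond of ring A.

Step 2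
Reactants: 2 1,4-dioxaspiro[4.4]non-7-en-7-yl trifluoromethanesulfonate; 3 (2-ethoxy-2-oxoethyl)zinc bromide
Product: 4 ethyl 2-(1,4-dioxaspiro[4.4]non-7-en-7-yl)acetate
Conditions: Pd(PPh3)4 (5 mol %), THF, 50 °C
Reagents that add atoms: none
Why: Negishi-type cross-coupling of the Reformatsky zinc enolate with the enol triflate under zerovalent palladium forms C1–C10 and leaves the alkene where the triflate placed it.

Step 3
Reactants: 4 ethyl 2-(1,4-dioxaspiro[4.4]non-7-en-7-yl)acetate
Product: 5 ethyl 2-diazo-2-(1,4-dioxaspiro[4.4]non-7-en-7-yl)acetate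
Conditions: 4-AcNHC6H4SO2N3, DBU, MeCN, 0 °C → rt
Reagents that add atoms: 4-acetamidobenzenesulfonyl azide, CC(=O)Nc1ccc(cc1)S(=O)(=O)N=[N+]=[N-]
Why: Regitz diazo transfer: DBU removes the allylic, ester-activated C10 hydrogen and the sulfonyl azide delivers N2, giving the conjugated vinyldiazoacetate without moving the ring double bond.

Step 4
Reactants: 6 (E)-but-2-enal
Product: 7 (1E,2E)-N-cyclohexylbut-2-en-1-imine
Conditions: c-C6H11NH2, K2CO3, Et2O, 0 °C → rt
Reagents that add atoms: cyclohexylamine, NC1CCCCC1
Why: Imine condensation gives a metalatable aldehyde equivalent; low temperature limits conjugate addition of the amine.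

Step 5
Reactants: 7 (1E,2E)-N-cyclohexylbut-2-en-1-imine; 8 tert-butyl bromoacetate
Product: 11 tert-butyl (3E)-3-formylpent-3-enoate, via alkylated imine 9 (not isolated), via deconjugated aldehyde 10 (not isolated)
Conditions: LiN(iPr)2, THF, −78 °C; 8, −78 → −20 °C; aq. (CO2H)2, Et2O, rt; Et3N (cat.), CH2Cl2, rt
Reagents that add atoms: water, O
Why: γ-Deprotonation gives the 1-azapentadienyl anion, which is alkylated at the α-carbon (C7) by the activated bromide (aza-enolate alkylation of an unsaturated imine), forming C7–C11. Mild acid hydrolysis and amine-mediated conjugation then give the thermodynamically favoured (E)-enal.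

Step 6
Reactants: 11 tert-butyl (3E)-3-formylpent-3-enoate
Product: 12 tert-butyl (3E)-3-[(tert-butyldimethylsilyloxy)methylidene]pent-4-enoate
Conditions: TBSOTf, Et3N, Et2O, 0 °C
Reagents that add atoms: tert-butyldimethylsilyl trifluoromethanesulfonate, CC(C)(C)[Si](C)(C)OS(=O)(=O)C(F)(F)F
Why: O-Silylation and γ-deprotonation of the s-trans enal (silyl dienol ether formation) place the silyloxy group trans to the new vinyl group, which is the (E)-enol ether needed for the cis C5/C6 pair.

Step 7
Reactants: 5 ethyl 2-diazo-2-(1,4-dioxaspiro[4.4]non-7-en-7-yl)acetate; 12 tert-butyl (3E)-3-[(tert-butyldimethylsilyloxy)methylidene]pent-4-enoate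
Product: 14 14-ethyl 12-tert-butyl (5R,6R)-6-(tert-butyldimethylsilyloxy)-3,3-(ethylenedioxy)-13,15-dinorguaia-1(10),7-diene-12,14-dioate, via cis-divinylcyclopropane 13 (not isolated)
Conditions: Rh2(S-DOSP)4 [dirhodium tetrakis((S)-N-(4-dodecylphenylsulfonyl)prolinate), 1 mol %], 12 (2 equiv), hexanes, −78 °C → rt (slow addition of 5), then 40 °C
Reagents that add atoms: none
Why: Rh2(S-DOSP)4 decomposes 5 with loss of N2 to a donor/acceptor rhodium vinylcarbenoid at C10, which cyclopropanates the monosubstituted C8=C9 bond of 12 (first bonding at the terminal C9, ester turned away from the diene) to give the cis-divinylcyclopropane 13. On warming, 13 undergoes a Cope rearrangement through the boat transition state required of cis-divinylcyclopropanes, breaking C8–C10, forming C5–C6 and keeping C9–C10, so that ring B closes as a cyclohepta-1,4-diene fused to ring A. The closest known reaction type is the dirhodium-catalysed tandem cyclopropanation/Cope rearrangement (formal [4+3] cycloaddition) of vinyldiazoacetates with 1-oxygenated butadienes. Ring B is thus closed by a [3,3]-sigmatropic ring expansion of a three-membered ring that was itself closed by carbene transfer. The relative configuration at C5 and C6 follows from the boat geometry: the silyloxy group of the (E)-enol ether and ring carbon C4 both point outward and the two hydrogens inward, giving cis H-5/H-6. The absolute configuration is set when the chiral catalyst selects the enantioface of C8=C9 and is passed on stereospecifically by the concerted rearrangement; the S catalyst is chosen from the accepted facial model and its mirror image is equally available. The step needs site selectivity for C8=C9 over the enol ether C6=C7, secured by the trisubstituted, trans-disposed enol ether (inert to bulky donor/acceptor carbenoids) and by the hydrocarbon solvent (which suppresses zwitterionic vinylogous addition); it also needs the pure (E)-diene, since a (Z)-enol ether would lead to the C6 epimer.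

Step 8
Reactants: 14 14-ethyl 12-tert-butyl (5R,6R)-6-(tert-butyldimethylsilyloxy)-3,3-(ethylenedioxy)-13,15-dinorguaia-1(10),7-diene-12,14-dioate
Product: 15 tert-butyl (5R,6R)-6-(tert-butyldimethylsilyloxy)-3,3-(ethylenedioxy)-14-hydroxy-13,15-dinorguaia-1(10),7-dien-12-oate
Conditions: iBu2AlH (2.2 equiv), CH2Cl2, −78 °C; aq. potassium sodium tartrate
Reagents that add atoms: none
Why: Low-temperature iBu2AlH reduction takes the conjugated ethyl ester to the allylic alcohol; the tert-butyl ester is sterically shielded and should react far more slowly at −78 °C.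

Step 9
Reactants: 15 tert-butyl (5R,6R)-6-(tert-butyldimethylsilyloxy)-3,3-(ethylenedioxy)-14-hydroxy-13,15-dinorguaia-1(10),7-dien-12-oate
Product: 16 tert-butyl (5R,6R)-3,3-(ethylenedioxy)-6,14-dihydroxy-13,15-dinorguaia-1(10),7-dien-12-oate
Conditions: HF·pyridine, pyridine, THF, 0 °C → rt
Reagents that add atoms: none
Why: Buffered fluoride cleaves the secondary silyl ether and leaves ketal and tert-butyl ester intact; the tert-butyl ester keeps the freed allylic alcohol from lactonising before C7 is set.

Step 10
Reactants: 16 tert-butyl (5R,6R)-3,3-(ethylenedioxy)-6,14-dihydroxy-13,15-dinorguaia-1(10),7-dien-12-oate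
Product: 17 tert-butyl (5R,6R)-14-(tert-butyldiphenylsilyloxy)-3,3-(ethylenedioxy)-6-hydroxy-13,15-dinorguaia-1(10),7-dien-12-oate
Conditions: TBDPSCl (1.05 equiv), imidazole, CH2Cl2, 0 °C
Reagents that add atoms: tert-butyldiphenylsilyl chloride, CC(C)(C)[Si](Cl)(c1ccccc1)c1ccccc1
Why: Steric differentiation in silylation: the bulky silyl chloride takes the primary C14 hydroxyl and leaves the hindered secondary C6 hydroxyl free as the directing group.

Step 11
Reactants: 17 tert-butyl (5R,6R)-14-(tert-butyldiphenylsilyloxy)-3,3-(ethylenedioxy)-6-hydroxy-13,15-dinorguaia-1(10),7-dien-12-oate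
Product: 18 tert-butyl (5R,6S,7S)-14-(tert-butyldiphenylsilyloxy)-3,3-(ethylenedioxy)-6-hydroxy-13,15-dinorguai-1(10)-en-12-oate
Conditions: [Ir(cod)(PCy3)(py)]PF6 (5 mol %), H2 (1 atm), CH2Cl2, 0 °C → rt
Reagents that add atoms: none
Why: Hydroxyl-directed homogeneous hydrogenation: the cationic iridium catalyst binds the C6 hydroxyl and delivers H2 to the α-face of the trisubstituted C7=C8 bond, so H-7 is cis to the C6 oxygen and C11 trans (7α-H). The tetrasubstituted C1=C10 bond next to the bulky silyl ether should be much slower.

Step 12
Reactants: 18 tert-butyl (5R,6S,7S)-14-(tert-butyldiphenylsilyloxy)-3,3-(ethylenedioxy)-6-hydroxy-13,15-dinorguai-1(10)-en-12-oate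
Product: 19 (5R,6S,7S)-14-(tert-butyldiphenylsilyloxy)-3,3-(ethylenedioxy)-13,15-dinorguai-1(10)-en-12,6-olide
Conditions: KOtBu (10 mol %), THF, 0 °C → rt
Reagents that add atoms: none
Why: Alkoxide-catalysed intramolecular transesterification (5-exo-trig lactonisation) closes the trans-fused γ-lactone ring C and releases tert-butoxide, which carries the chain.

Step 13
Reactants: 19 (5R,6S,7S)-14-(tert-butyldiphenylsilyloxy)-3,3-(ethylenedioxy)-13,15-dinorguai-1(10)-en-12,6-olide
Product: 21 14-(tert-butyldiphenylsilyloxy)-3-oxo-13,15-dinorguai-1-en-12,6-olide (C10 epimers), via β,γ-enone 20 (not isolated)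
Conditions: PPTS, acetone–H2O (10:1), 55 °C; then Et3N, CH2Cl2, rt
Reagents that add atoms: water, O
Why: Acid-catalysed ketal hydrolysis unveils the C3 ketone, and triethylamine then shifts the doubly activated C2 hydrogen so that C1=C10 moves into conjugation (β,γ- to α,β-enone isomerisation). The new C10 centre is of no consequence because it is erased in step 20.

Step 14
Reactants: 21 14-(tert-butyldiphenylsilyloxy)-3-oxo-13,15-dinorguai-1-en-12,6-olide (C10 epimers)
Product: 24 14-(tert-butyldiphenylsilyloxy)-3-oxoguaia-1,4(15),11(13)-trien-12,6-olide (C10 epimers), via bis-Mannich base 22 (not isolated), via bis-ammonium diiodide 23 (not isolated)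
Conditions: LiN(iPr)2 (2.4 equiv), THF, −78 °C; CH2=NMe2+ I− (4 equiv), −78 °C → rt; MeI, THF, rt; aq. NaHCO3, CH2Cl2, rt
Reagents that add atoms: dimethylmethyleneiminium iodide, C=[N+](C)C.[I-]
Why: Double Mannich methylenation: kinetic deprotonation gives the α'-enolate of the enone (C4) and the lactone enolate (C11), and both are aminomethylated by the iminium salt. Exhaustive methylation and elimination of trimethylamine with a weak base then give both exocyclic methylenes; no Michael acceptor is present while strong base is in the flask.

Step 15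
Reactants: 24 14-(tert-butyldiphenylsilyloxy)-3-oxoguaia-1,4(15),11(13)-trien-12,6-olide (C10 epimers)
Product: 25 14-hydroxy-3-oxoguaia-1,4(15),11(13)-trien-12,6-olide (C10 epimers)
Conditions: HF·pyridine, THF, 0 °C → rt
Reagents that add atoms: none
Why: Fluoride cleaves the primary silyl ether under non-basic conditions that the dienone and the methylene lactone tolerate.

Step 16
Reactants: 25 14-hydroxy-3-oxoguaia-1,4(15),11(13)-trien-12,6-olide (C10 epimers)
Product: 26 14-(methanesulfonyloxy)-3-oxoguaia-1,4(15),11(13)-trien-12,6-olide (C10 epimers)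
Conditions: (MeSO2)2O, pyridine, CH2Cl2, 0 °C
Reagents that add atoms: methanesulfonic anhydride, CS(=O)(=O)OS(C)(=O)=O
Why: Sulfonylation of the primary alcohol uses a base (pyridine) too weak to trigger elimination or to exchange the acidic C5 hydrogen.

Step 17
Reactants: 27 desacylcynaropicrin (3β,8α-dihydroxyguaia-4(15),10(14),11(13)-trien-12,6α-olide)
Product: 28 8α-hydroxy-3-oxoguaia-4(15),10(14),11(13)-trien-12,6α-olide
Conditions: MnO2 (activated, excess), CH2Cl2, rt
Reagents that add atoms: none
Why: Manganese dioxide oxidises only the allylic C3 hydroxyl (chemoselective allylic alcohol oxidation); the saturated C8 carbinol is untouched.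

Step 18
Reactants: 28 8α-hydroxy-3-oxoguaia-4(15),10(14),11(13)-trien-12,6α-olide
Product: 29 8β-formyloxy-3-oxoguaia-4(15),10(14),11(13)-trien-12,6α-olide
Conditions: PPh3, DIAD (betaine pre-formed), HCO2H, THF, 0 °C → rt
Reagents that add atoms: formic acid, O=CO
Why: Mitsunobu reaction: the C8 oxygen is activated as an alkoxyphosphonium ion and displaced by formate with inversion (SN2), turning 8α into 8β. Pre-forming the betaine keeps free phosphine away from the exocyclic enone.

Step 19
Reactants: 29 8β-formyloxy-3-oxoguaia-4(15),10(14),11(13)-trien-12,6α-olide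
Product: 30 8β-hydroxy-3-oxoguaia-4(15),10(14),11(13)-trien-12,6α-olide
Conditions: KHCO3, THF–H2O (1:1), rt
Reagents that add atoms: none
Why: Formate esters hydrolyse under weakly basic aqueous conditions in which water should not add to the exocyclic enone or the methylene lactone.

Step 20
Reactants: 26 14-(methanesulfonyloxy)-3-oxoguaia-1,4(15),11(13)-trien-12,6-olide (C10 epimers); 30 8β-hydroxy-3-oxoguaia-4(15),10(14),11(13)-trien-12,6α-olide
Product: 33 target CNP0178208.1, via trienone 31 (not isolated), via Diels–Alder adduct 32 (not isolated)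
Conditions: 30 (2.5 equiv), Et3N (3 equiv), BHT (cat.), degassed PhMe, rt → 45 °C
Reagents that add atoms: none
Why: Triethylamine removes the activated C10 hydrogen with loss of mesylate (β-elimination) to give the s-cis-locked dienone 31. This is trapped by the exocyclic enone of 30 in an endo Diels–Alder reaction on the α-face of unit B and on the diene face anti to C6, forming C2–C4' and C14–C15' in the "ortho" orientation known for the dimerisation of dehydrozaluzanin-type monomers. The same amine then moves the doubly activated C2 hydrogen of adduct 32 to C10 (β,γ- to α,β-enone isomerisation); in an apolar solvent this 1,3-prototropy should proceed within the ion pair, returning the hydrogen to the face it left and giving the 10α-H configuration, while the weak base should leave C5 untouched.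

## Compound list

1 | 1,4-dioxaspiro[4.4]nonan-7-one | O=C1CCC2(C1)OCCO2 | starting material
2 | 1,4-dioxaspiro[4.4]non-7-en-7-yl trifluoromethanesulfonate | O=S(=O)(OC1=CCC2(C1)OCCO2)C(F)(F)F | intermediate
3 | (2-ethoxy-2-oxoethyl)zinc bromide, BrZnCH2CO2Et | CCOC(=O)C[Zn]Br | starting material
4 | ethyl 2-(1,4-dioxaspiro[4.4]non-7-en-7-yl)acetate | CCOC(=O)CC1=CCC2(C1)OCCO2 | intermediate
5 | ethyl 2-diazo-2-(1,4-dioxaspiro[4.4]non-7-en-7-yl)acetate | CCOC(=O)C(=[N+]=[N-])C1=CCC2(C1)OCCO2 | intermediate
6 | (E)-but-2-enal (crotonaldehyde) | C/C=C/C=O | starting material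
7 | (1E,2E)-N-cyclohexylbut-2-en-1-imine | C/C=C/C=N/C1CCCCC1 | intermediate
8 | tert-butyl bromoacetate | CC(C)(C)OC(=O)CBr | starting material
9 | tert-butyl 3-[(cyclohexylimino)methyl]pent-4-enoate (racemic) | C=CC(CC(=O)OC(C)(C)C)/C=N/C1CCCCC1 | intermediate (not isolated)
10 | tert-butyl 3-formylpent-4-enoate (racemic) | C=CC(CC(=O)OC(C)(C)C)C=O | intermediate (not isolated)
11 | tert-butyl (3E)-3-formylpent-3-enoate | C/C=C(CC(=O)OC(C)(C)C)/C=O | intermediate
12 | tert-butyl (3E)-3-[(tert-butyldimethylsilyloxy)methylidene]pent-4-enoate | C=C/C(CC(=O)OC(C)(C)C)=C/O[Si](C)(C)C(C)(C)C | intermediate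
13 | ethyl (1R,2S)-2-[(1E)-4-tert-butoxy-1-(tert-butyldimethylsilyloxy)-4-oxobut-1-en-2-yl]-1-(1,4-dioxaspiro[4.4]non-7-en-7-yl)cyclopropane-1-carboxylate | CCOC(=O)[C@@]1(C[C@H]1/C(CC(=O)OC(C)(C)C)=C/O[Si](C)(C)C(C)(C)C)C2=CCC3(C2)OCCO3 | intermediate (not isolated)
14 | 14-ethyl 12-tert-butyl (5R,6R)-6-(tert-butyldimethylsilyloxy)-3,3-(ethylenedioxy)-13,15-dinorguaia-1(10),7-diene-12,14-dioate (5β-H, 6β-H) | CCOC(=O)C1=C2CC3(OCCO3)C[C@H]2[C@@H](O[Si](C)(C)C(C)(C)C)C(CC(=O)OC(C)(C)C)=CC1 | intermediate (key-step product)
15 | tert-butyl (5R,6R)-6-(tert-butyldimethylsilyloxy)-3,3-(ethylenedioxy)-14-hydroxy-13,15-dinorguaia-1(10),7-dien-12-oate | OCC1=C2CC3(OCCO3)C[C@H]2[C@@H](O[Si](C)(C)C(C)(C)C)C(CC(=O)OC(C)(C)C)=CC1 | intermediate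
16 | tert-butyl (5R,6R)-3,3-(ethylenedioxy)-6,14-dihydroxy-13,15-dinorguaia-1(10),7-dien-12-oate | OCC1=C2CC3(OCCO3)C[C@H]2[C@@H](O)C(CC(=O)OC(C)(C)C)=CC1 | intermediate
17 | tert-butyl (5R,6R)-14-(tert-butyldiphenylsilyloxy)-3,3-(ethylenedioxy)-6-hydroxy-13,15-dinorguaia-1(10),7-dien-12-oate | CC(C)(C)[Si](OCC1=C2CC3(OCCO3)C[C@H]2[C@@H](O)C(CC(=O)OC(C)(C)C)=CC1)(c1ccccc1)c1ccccc1 | intermediate
18 | tert-butyl (5R,6S,7S)-14-(tert-butyldiphenylsilyloxy)-3,3-(ethylenedioxy)-6-hydroxy-13,15-dinorguai-1(10)-en-12-oate (5β-H, 6β-H, 7α-H) | CC(C)(C)[Si](OCC1=C2CC3(OCCO3)C[C@H]2[C@@H](O)[C@H](CC(=O)OC(C)(C)C)CC1)(c1ccccc1)c1ccccc1 | intermediate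
19 | (5R,6S,7S)-14-(tert-butyldiphenylsilyloxy)-3,3-(ethylenedioxy)-13,15-dinorguai-1(10)-en-12,6-olide | CC(C)(C)[Si](OCC1=C2CC3(OCCO3)C[C@H]2[C@H]4OC(=O)C[C@@H]4CC1)(c1ccccc1)c1ccccc1 | intermediate
20 | 14-(tert-butyldiphenylsilyloxy)-3-oxo-13,15-dinorguai-1(10)-en-12,6-olide (5β-H, 6β-H, 7α-H) | O=C1CC2=C(CO[Si](C(C)(C)C)(c4ccccc4)c5ccccc5)CC[C@H]3CC(=O)O[C@@H]3[C@@H]2C1 | intermediate (not isolated)
21 | 14-(tert-butyldiphenylsilyloxy)-3-oxo-13,15-dinorguai-1-en-12,6-olide (5β-H, 6β-H, 7α-H; C10 epimers, centre left open) | O=C1C[C@@H]2C(=C1)C(CO[Si](C(C)(C)C)(c4ccccc4)c5ccccc5)CC[C@H]3CC(=O)O[C@@H]32 | intermediate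
22 | 4,11-bis(dimethylaminomethyl) derivative of 21 (epimers at C4, C10, C11) | O=C1C(CN(C)C)[C@@H]2C(=C1)C(CO[Si](C(C)(C)C)(c4ccccc4)c5ccccc5)CC[C@H]3C(CN(C)C)C(=O)O[C@@H]32 | intermediate (not isolated)
23 | 4,11-bis(trimethylammoniomethyl) diiodide from 22 | O=C1C(C[N+](C)(C)C)[C@@H]2C(=C1)C(CO[Si](C(C)(C)C)(c4ccccc4)c5ccccc5)CC[C@H]3C(C[N+](C)(C)C)C(=O)O[C@@H]32.[I-].[I-] | intermediate (not isolated)
24 | 14-(tert-butyldiphenylsilyloxy)-3-oxoguaia-1,4(15),11(13)-trien-12,6-olide (5β-H, 6β-H, 7α-H; C10 epimers) | C=C1C(=O)C=C2C(CO[Si](C(C)(C)C)(c4ccccc4)c5ccccc5)CC[C@H]3C(=C)C(=O)O[C@@H]3[C@H]12 | intermediate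
25 | 14-hydroxy-3-oxoguaia-1,4(15),11(13)-trien-12,6-olide (5β-H, 6β-H, 7α-H; C10 epimers) | C=C1C(=O)C=C2C(CO)CC[C@H]3C(=C)C(=O)O[C@@H]3[C@H]12 | intermediate
26 | 14-(methanesulfonyloxy)-3-oxoguaia-1,4(15),11(13)-trien-12,6-olide (5β-H, 6β-H, 7α-H; C10 epimers) | C=C1C(=O)C=C2C(COS(C)(=O)=O)CC[C@H]3C(=C)C(=O)O[C@@H]3[C@H]12 | intermediate
27 | desacylcynaropicrin, 3β,8α-dihydroxyguaia-4(15),10(14),11(13)-trien-12,6α-olide (1α-H, 5α-H, 6β-H, 7α-H) | C=C1[C@@H](O)C[C@H]2C(=C)C[C@H](O)[C@H]3C(=C)C(=O)O[C@@H]3[C@H]21 | starting material
28 | 8α-hydroxy-3-oxoguaia-4(15),10(14),11(13)-trien-12,6α-olide | C=C1C(=O)C[C@H]2C(=C)C[C@H](O)[C@H]3C(=C)C(=O)O[C@@H]3[C@H]21 | intermediate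
29 | 8β-formyloxy-3-oxoguaia-4(15),10(14),11(13)-trien-12,6α-olide | C=C1C(=O)C[C@H]2C(=C)C[C@@H](OC=O)[C@H]3C(=C)C(=O)O[C@@H]3[C@H]21 | intermediate
30 | 8β-hydroxy-3-oxoguaia-4(15),10(14),11(13)-trien-12,6α-olide (unit B) | C=C1C(=O)C[C@H]2C(=C)C[C@@H](O)[C@H]3C(=C)C(=O)O[C@@H]3[C@H]21 | intermediate
31 | 3-oxoguaia-1,4(15),10(14),11(13)-tetraen-12,6α-olide (5β-H, 6β-H, 7α-H; unit A trienone) | C=C1C(=O)C=C2C(=C)CC[C@H]3C(=C)C(=O)O[C@@H]3[C@H]12 | intermediate (not isolated)
32 | Diels–Alder adduct, the 1(10)-ene β,γ-unsaturated ketone isomer of 33 with H-2 on the face of C6 and C2 bound to the α-face of C4' | C=C1C(=O)[C@@H]2C3=C(CC[C@H]4C(=C)C(=O)O[C@@H]4[C@H]13)CC[C@]21C(=O)C[C@H]2C(=C)C[C@@H](O)[C@H]3C(=C)C(=O)O[C@@H]3[C@H]21 | intermediate (not isolated)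
33 | CNP0178208.1 (unit A: 5β-H, 6β-H, 7α-H, 10α-H; unit B: 1'α-H, 5'α-H, 6'β-H, 7'α-H, 8'β-OH; C2 on the α-face of C4') | C=C1C(=O)C2=C3[C@H](CC[C@H]4C(=C)C(=O)O[C@@H]4[C@H]13)CC[C@]21C(=O)C[C@H]2C(=C)C[C@@H](O)[C@H]3C(=C)C(=O)O[C@@H]3[C@H]21 | target

## Step count and least certain steps

Total: 20 steps. Longest linear sequence: 14 steps (steps 1–3, 7–16 and 20, from 1).

**Step 7 (key step).** What may go wrong: insufficient enantioface discrimination by the prolinate catalyst for this pairing of a ring-bound vinylcarbenoid with a 2-substituted diene, or a sense of induction opposite to the model. The carbenoid may also be partly diverted to the enol ether double bond or to vinylogous addition. Fallback (auxiliary control in place of catalyst control): setting out from 4, saponification gives 2-(1,4-dioxaspiro[4.4]non-7-en-7-yl)acetic acid F1. Carbodiimide esterification with (S)-pantolactone (or its enantiomer, whichever is matched) gives the pantolactonyl ester F2, and diazo transfer gives the pantolactonyl vinyldiazoacetate F3. Decomposition with achiral Rh2(O2CC7H15)4 in the presence of 12 passes through the pantolactonyl cis-divinylcyclopropane F4 to the pantolactonyl cycloheptadiene ester F5, the auxiliary shielding one face of the carbenoid. Reduction of F5 with iBu2AlH removes the auxiliary and returns to the route at 15.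

**Step 20.** What may go wrong: self-condensation of 31 before it meets 30; return of the proton to C10 from the medium instead of within the ion pair, or later re-enolisation, either of which would erode the C10 configuration; slow base-induced exchange at C5. Fallback (catalyst control in place of the substrate-directed shift): the sequence is stopped at adduct 32, which is isolated with exclusion of air. The β,γ- to α,β-isomerisation is then run separately with a cinchona-alkaloid-derived bifunctional proton-transfer catalyst (a quinine- or quinidine-derived 6'-hydroxy base), the pseudo-enantiomer being chosen so that the proton is delivered to the required face of C10. This sets out from 32, involves no new compound (entry F0) and returns at 33.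

**Step 18.** What may go wrong: elimination of the activated C8 oxygen toward the allylic C9 instead of substitution, or capture of the phosphine by the exocyclic enone. Fallback (sulfonate displacement by nitrite, Lattrell–Dax inversion): from 28, triflic anhydride and pyridine give the 8α-trifluoromethanesulfonate F6. Tetrabutylammonium nitrite in toluene displaces it with inversion to the 8β-nitrite ester F7, which hydrolyses on aqueous work-up and returns to the route at 30, bypassing 29.

**Step 14.** What may go wrong: incomplete formation of the ketone/lactone dianion, γ- instead of α'-deprotonation of the enone, or acylation of the C4 enolate by the lactone carbonyl, which lies on the same face. Fallback (sequential, the lactone first while the ketone is still a ketal): from 19, the same Mannich sequence on the lactone alone gives the 11-(dimethylaminomethyl) lactone ketal F8, its methiodide F9 and, after elimination, the α-methylene lactone ketal F10. Ketal hydrolysis (through the β,γ-enone F11) and triethylamine give the conjugated enone F12. C15 is then introduced under weakly acidic conditions by direct α'-methylenation with paraformaldehyde and a secondary ammonium trifluoroacetate, which returns to the route at 24.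

**Step 8.** What may go wrong: competing reduction of the tert-butyl ester, or stalling of the hindered tetrasubstituted enoate. Fallback (hydrolysis and borohydride reduction of an activated acid): from 14, LiOH saponifies only the ethyl ester to the carboxylic acid F13 (tert-butyl esters resist hydroxide). Isobutyl chloroformate and N-methylmorpholine give the mixed carbonic anhydride F14, and NaBH4 reduces it to 15.

## Further compounds

F1 | step 7 | 2-(1,4-dioxaspiro[4.4]non-7-en-7-yl)acetic acid | OC(=O)CC1=CCC2(C1)OCCO2
F2 | step 7 | (S)-pantolactonyl 2-(1,4-dioxaspiro[4.4]non-7-en-7-yl)acetate | CC1(C)COC(=O)[C@H]1OC(=O)CC2=CCC3(C2)OCCO3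
F3 | step 7 | (S)-pantolactonyl 2-diazo-2-(1,4-dioxaspiro[4.4]non-7-en-7-yl)acetate | CC1(C)COC(=O)[C@H]1OC(=O)C(=[N+]=[N-])C2=CCC3(C2)OCCO3
F4 | step 7 | pantolactonyl cis-divinylcyclopropane (pantolactonyl ester analogue of 13) | CC1(C)COC(=O)[C@H]1OC(=O)[C@@]2(C[C@H]2/C(CC(=O)OC(C)(C)C)=C/O[Si](C)(C)C(C)(C)C)C3=CCC4(C3)OCCO4
F5 | step 7 | pantolactonyl cycloheptadiene ester (pantolactonyl ester analogue of 14) | CC1(C)COC(=O)[C@H]1OC(=O)C2=C3CC4(OCCO4)C[C@H]3[C@@H](O[Si](C)(C)C(C)(C)C)C(CC(=O)OC(C)(C)C)=CC2
F0 | step 20 | none | none
F6 | step 18 | 8α-trifluoromethanesulfonate of 28 | C=C1C(=O)C[C@H]2C(=C)C[C@H](OS(=O)(=O)C(F)(F)F)[C@H]3C(=C)C(=O)O[C@@H]3[C@H]21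
F7 | step 18 | 8β-nitrite ester of 30 | C=C1C(=O)C[C@H]2C(=C)C[C@@H](ON=O)[C@H]3C(=C)C(=O)O[C@@H]3[C@H]21
F8 | step 14 | 11-(dimethylaminomethyl) lactone ketal from 19 | CC(C)(C)[Si](OCC1=C2CC3(OCCO3)C[C@H]2[C@H]4OC(=O)C(CN(C)C)[C@@H]4CC1)(c1ccccc1)c1ccccc1
F9 | step 14 | methiodide of F8 | CC(C)(C)[Si](OCC1=C2CC3(OCCO3)C[C@H]2[C@H]4OC(=O)C(C[N+](C)(C)C)[C@@H]4CC1)(c1ccccc1)c1ccccc1.[I-]
F10 | step 14 | α-methylene lactone ketal | CC(C)(C)[Si](OCC1=C2CC3(OCCO3)C[C@H]2[C@H]4OC(=O)C(=C)[C@@H]4CC1)(c1ccccc1)c1ccccc1
F11 | step 14 | β,γ-enone with α-methylene lactone | O=C1CC2=C(CO[Si](C(C)(C)C)(c4ccccc4)c5ccccc5)CC[C@H]3C(=C)C(=O)O[C@@H]3[C@@H]2C1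
F12 | step 14 | conjugated enone with α-methylene lactone (C10 epimers) | O=C1C[C@@H]2C(=C1)C(CO[Si](C(C)(C)C)(c4ccccc4)c5ccccc5)CC[C@H]3C(=C)C(=O)O[C@@H]32
F13 | step 8 | C14 carboxylic acid from 14 | OC(=O)C1=C2CC3(OCCO3)C[C@H]2[C@@H](O[Si](C)(C)C(C)(C)C)C(CC(=O)OC(C)(C)C)=CC1
F14 | step 8 | mixed isobutyl carbonic anhydride of F13 | CC(C)COC(=O)OC(=O)C1=C2CC3(OCCO3)C[C@H]2[C@@H](O[Si](C)(C)C(C)(C)C)C(CC(=O)OC(C)(C)C)=CC1
A1 | alternative 1 | spiro-dione pentacycle (rings A, B, C, D and dione ring E) | O=C1CCC(=O)C12CC=C3CC[C@H]4C(=C)C(=O)O[C@@H]4[C@@H]5CC6(OCCO6)[C@@H]2[C@@H]35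
A2 | alternative 2 | 8-O-(tert-butyldimethylsilyl)-8β-hydroxydehydrocostus lactone | C=C1CC[C@H]2C(=C)C[C@@H](O[Si](C)(C)C(C)(C)C)[C@H]3C(=C)C(=O)O[C@@H]3[C@H]21
A3 | alternative 3 | 13-nor unit B (8β-hydroxy-13-nordehydrocostus lactone) | C=C1CC[C@H]2C(=C)C[C@@H](O)[C@H]3CC(=O)O[C@@H]3[C@H]21
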